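## Structural features

The target is built from two naphthalene-derived bicycles. Each is a 5,7,8-trihydroxylated benzene ring fused to an oxidised six-membered carbocycle: a 1,4-naphthoquinone (C1–C4, C4a, C8a) and a naphthalene-1,2,4(3H)-trione (C1'–C4', C4a', C8a'). The halves are held together by one ether oxygen only, which joins the sp2 quinone carbon C2 to the quaternary sp3 carbon C3'. C3' (S) is the single stereocentre; it carries ethyl and the ether oxygen and lies between the C2' and C4' carbonyls, so it has no neighbouring stereocentre and cannot epimerise by enolisation. The fragile parts are the vicinal C1'/C2' diketone with its 1,3-relationship to C4' (open to benzilic-type and retro-Claisen cleavage by base), the ether, which is at once a hindered tertiary alkyl ether and a vinylogous ester of the quinone, and six oxidation-prone phenols. Because the 5,7,8-pattern makes each half unsymmetrical, regiochemistry has to be controlled twice. The real difficulty is the congested C3'–O–C2 linkage with control of absolute configuration, followed by raising C1' and C2' to carbonyls without losing it. The plan uses the fully substituted quinone ring: the C2–O and C3–ethyl neighbours, flanked by the C1 and C4 carbonyls, map onto the alkoxy- and ethyl-bearing carbons of a 4-aryl-4-hydroxycyclobutenone, whose electrocyclic ring expansion makes the C4–C4a bond.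

## Logic of the disconnections

**25 ⇒ 24.** The six aryl O–CH3 bonds are cut (formed last in reverse, cleaved last forward). Free phenols would not survive an aryllithium, OsO4 or activated DMSO. In 24, C3' sits between two carbonyls and can neither ionise nor be displaced, so this is the safest point for a strong Lewis acid. The gain is that every earlier intermediate is neutral, soluble and non-acidic. The demand is a reagent that cleaves six ethers but spares the vinylogous ester and the diketone.

**24 ⇒ 23 ⇒ 22.** The C1'=O and C2'=O π bonds are traced back to two C–OH bonds and then to the C1'=C2' alkene. The diketone is the most electrophilic, base-sensitive function and is therefore carried as an inert styrene-type alkene. Both carbinols are oxidised, so the dihydroxylation needs no facial control. The demand is that the oxidant choose the electron-rich disubstituted alkene over the tetrasubstituted quinone alkene, and that diol oxidation not cleave the C1'–C2' bond.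

**22 ⇒ 21.** Only the oxidation level changes (two O–H bonds). The ring expansion delivers the hydroquinone, so a mild neutral oxidant is required.

**21 ⇒ 18.** The C4–C4a bond is cut and the quinone carbocycle contracts to a four-membered ring. This removes a ring from the skeleton and reduces the regiochemical problem of the quinone half to the order of substituents on a cyclobutenone. The demand is a thermal process that tolerates the allylic tertiary ether.

**18 ⇒ 16 + 4 (through 17).** The C1–C8a bond (aryl to carbinol carbon) is cut. This detaches the whole benzenoid ring of the quinone half as a simple bromide. The aryl metal must add to the squarate carbonyl next to the alkoxy-bearing carbon and must ignore the ketone C4'.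

**16 ⇒ 10 + 15.** The O–C2 bond is cut. The hindered tertiary oxygen is joined to a small, very electrophilic vinylogous acid chloride instead of a quinone, and the chiral half is separated from an achiral C4 unit. The demand is O-substitution faster than rearrangement of the α-ketol alkoxide, and non-acidic handling of the product.

**15 ⇒ 14 ⇒ 13 ⇒ 11.** The C–Cl, the O–CH3 and the ring C–ethyl bonds are cut in turn. One carbon nucleophile adds to 11, acid removes methanol, and methoxy is exchanged for hydroxy and then chlorine. The demand is clean mono-addition.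

**10 ⇒ 9.** The C3'–OH bond is cut; the dienone becomes an aromatic naphthol. One forward step creates the stereocentre, the C4' ketone and the C1'=C2' alkene placeholder. It must oxygenate the ethyl-bearing ortho carbon and not the free para carbon, with face control from a chiral reagent.

**9 ⇒ 7 ⇒ 6 ⇒ 4 + 5.** The acyl–aryl bond C4'–C4a' is cut (ring closure at the only ortho position that can give a six-membered ring), then the α-C–ethyl bond, then the aryl–vinyl bond. The second naphthalene thus reduces to the same bromide 4 that serves the quinone half. The demands are α- and not γ-alkylation, and E-to-Z equilibration during ring closure.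

**4 ⇒ 3 ⇒ 1.** Two O–CH3 bonds and the aryl C–O bond that replaces the formyl group are cut. This leads to a cheap aldehyde in which bromine already stands ortho to oxygen in the required 1,2,3,5-pattern.

## Other disconnections considered

Alternative 1: This cut removes the C3'–O bond and the C2' carbonyl oxygen in one operation. The hexamethyl ether A2 (the same substance as 24) is traced to the symmetrical ether A1, in which one oxygen joins C2 of two identical 3-ethyl-5,7,8-trimethoxy-1,4-naphthoquinone units. Forward, one of the two equivalent C2'=C3' bonds would be epoxidised under a chiral nucleophilic-epoxidation catalyst. C2' is then a ketal carbon; its epoxide C–O bond opens with help from the ether oxygen, the C3' alkoxide adds to C2 of the other quinone to form a five-membered spiro-ketal, and collapse of that ketal transfers the quinonyl group from the old oxygen to the new one, leaving the old oxygen as the C2' carbonyl.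
- In favour: A1 comes from one building block used twice; stereocentre, hindered ether and C2' carbonyl arise together; no dihydroxylation/oxidation pair is needed.
- Against: A1 is a vinylogous anhydride, hard to make on a haloquinone and easy to cleave with the peroxide nucleophile the epoxidation needs. Its tetrasubstituted, donor-substituted double bond is a poor substrate class for asymmetric nucleophilic epoxidation. The cascade has no close model, and hydrolysis, double epoxidation and opening at C3' compete.
- Comparison: both routes reach the same compound (A2 = 24), so the last step and its risk are equal. In step economy and convergence the alternative is clearly the better, at roughly half the operations. In mechanistic security the chosen plan is better, since each bond is made by a reaction type with precedent and the stereocentre is set on a simple naphthol that can be enriched before it is committed.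

Alternative 2: The cut is the C4'–C3' bond at the oxidation level of a tetralone; ketol A4 is opened to keto aldehyde A3. Forward, a chiral triazolium-derived carbene converts the aldehyde carbon (C4') into an acyl-anion equivalent that adds to the tethered ethyl ketone (C3'), closing the six-membered ring and creating the tertiary carbinol.
- In favour: the intramolecular crossed benzoin reaction of aldehyde–ketones to six-membered tertiary α-ketols is an established catalytic, metal-free enantioselective process. The absolute configuration is probably set more securely than by reagent-controlled dearomatisation of 9; on this point the alternative is the better.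
- Against: it addresses only the stereocentre and would replace steps 3–6, not the ring expansion; the ether and the quinone half would still come from the squarate sequence. A4 (the same substance as F5 below) lacks the C1'=C2' bond, which must be introduced by benzylic dehydrogenation to reach 10. A3 needs about three steps from 4 (chain attachment, hydrogenation, formylation para to a methoxy group).
- Comparison: the two plans meet at 10 and are equal from there on. The benzoin closure is more predictable in stereochemical outcome but brings a less predictable desaturation. The chosen plan is shorter by about two steps.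

Alternative 3: Three bonds of the quinone ring are cut at once, C4–C3, C2–C1 and C1–C8a. Naphthol A7 is taken apart into the aryl(methoxy)carbene complex of zerovalent chromium A5, the ynol ether A6 and one carbon monoxide ligand. Forward, heating A5 with A6 inserts alkyne and CO and closes the ring as a 4-methoxy-1-naphthol, which oxidative demethylation (for example (NH4)2Ce(NO3)6) would turn into the quinone.
- In favour: three C–C bonds and the ring form in one operation, at a lower temperature than a cyclobutenone opening (on both points the alternative is the better). The hindered ether is again made before the ring, and no aryllithium meets a ketone because C4' is carried as a silyl ether.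
- Against: the ynol ether synthesis needs strongly basic organolithium steps, so the C4' ketone must be reduced, protected, deprotected and re-oxidised (three to four extra operations, of which the last can be merged with the diol oxidation). With C4' as a carbinol, A6 and A7 are 1,2-dihydronaphthalene-1,2-diol derivatives that can aromatise by loss of the C3' oxygen substituent, a liability that the ketone of 10, 16 and 18 suppresses. Regiochemistry of alkyne insertion rests on the steric difference between the two ends of an electron-rich ynol ether, a substrate class prone to cyclobutenone and indene side paths. A stoichiometric chromium carbonyl is consumed.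
- Comparison: both plans build the quinone carbocycle onto a finished arene with the ether already in place, both leave C3' untouched, and both need the same late alkene-to-diketone oxidation and demethylation (equal on these points). In the chosen plan the regiochemistry follows from the order of two additions to the squarate and from the single free ortho position, which is more dependable than alkyne polarity. It is also shorter because it needs no redox detour at C4'.

Key step: step 12

Remark on locants: unprimed locants (C1–C8a) refer to the quinone half and primed locants to the trione half of the target; they are kept for the corresponding atoms of all intermediates.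
Remark on descriptors: the spatial arrangement at C3' is the same from 10 to 25. It is named R while C2' is an alkene or carbinol carbon (10, 16, 18–23) and S once C2' is a carbonyl (24, 25), because the CIP ranking of C2' and C4' is then reversed.
Remark on numbering: enolates, alkoxides and carboxylates of numbered compounds are treated as forms of those compounds and carry no number of their own.
Assumption: the enantiomer of the chiral iodyl reagent in step 6 that leads to (R)-10 is taken to be identifiable in a test reaction; the route is written for that enantiomer.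

## Route

Step 1
Reactants: 1 5-bromovanillin (3-bromo-4-hydroxy-5-methoxybenzaldehyde)
Product: 3 2-bromo-6-methoxybenzene-1,4-diol, via formate ester 2 (not isolated)
Conditions: H2O2 (30% aq.), NaOH, H2O, N2, 0 °C → rt; then aq. HCl
Reagents that add atoms: hydrogen peroxide, OO
Why: Dakin oxidation of a para-hydroxybenzaldehyde: hydroperoxide adds to the aldehyde, the aryl group migrates to oxygen and the formate is hydrolysed in the same basic medium; bromine and the methoxy group are untouched.

Step 2
Reactants: 3 2-bromo-6-methoxybenzene-1,4-diol
Product: 4 1-bromo-2,3,5-trimethoxybenzene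
Conditions: MeI, K2CO3, acetone, N2, reflux
Reagents that add atoms: iodomethane, CI
Why: Williamson O-methylation of both phenols; exclusion of air keeps the hydroquinone from oxidising before it is capped.

Step 3
Reactants: 4 1-bromo-2,3,5-trimethoxybenzene; 5 but-3-enoic acid
Product: 6 (E)-4-(2,3,5-trimethoxyphenyl)but-3-enoic acid
Conditions: Pd(OAc)2 (cat.), P(o-tol)3 (cat.), Et3N, MeCN, 85 °C; then aq. HCl
Reagents that add atoms: none
Why: Heck reaction: the aryl group adds to the terminal alkene carbon and β-hydride elimination towards the benzylic hydrogen gives the E styrene-type alkene, conjugated with the arene and not with the carboxylate.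

Step 4
Reactants: 6 (E)-4-(2,3,5-trimethoxyphenyl)but-3-enoic acid
Product: 7 (E)-2-ethyl-4-(2,3,5-trimethoxyphenyl)but-3-enoic acid (racemic)
Conditions: LiN(iPr)2 (2.2 equiv), THF, −78 → 0 °C; EtI, −78 °C → rt; then aq. HCl
Reagents that add atoms: iodoethane, CCI
Why: Alkylation of the dienediolate of a β,γ-unsaturated acid, which reacts with alkyl halides at the α-carbon; the new stereocentre is racemic and is erased in step 5.

Step 5
Reactants: 7 (E)-2-ethyl-4-(2,3,5-trimethoxyphenyl)but-3-enoic acid
Product: 9 2-ethyl-5,6,8-trimethoxynaphthalen-1-ol, via naphthyl acetate 8 (not isolated)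
Conditions: Ac2O, NaOAc, 140 °C; then K2CO3 (cat.), MeOH, N2, rt
Reagents that add atoms: none
Why: Classical benzannulation of a 4-arylbut-3-enoic acid: the mixed anhydride equilibrates through its dienolate to the Z geometry and acylates the only ortho position of the arene (ortho and para to methoxy groups) in a Friedel–Crafts-type six-ring closure; the naphthol is trapped as acetate 8 and freed by methanolysis.

Step 6
Reactants: 9 2-ethyl-5,6,8-trimethoxynaphthalen-1-ol
Product: 10 (2R)-2-ethyl-2-hydroxy-5,6,8-trimethoxynaphthalen-1(2H)-one
Conditions: enantiopure 4,4',6,6'-tetra-tert-butyl-2,2'-bis(iodyl)biphenyl (1 equiv), CH2Cl2, −40 → 0 °C; then aq. Na2S2O3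
Reagents that add atoms: 4,4',6,6'-tetra-tert-butyl-2,2'-bis(iodyl)biphenyl (single atropisomer), CC(C)(C)c1cc(I(=O)=O)c(-c2c(I(=O)=O)cc(C(C)(C)C)cc2C(C)(C)C)c(C(C)(C)C)c1
Why: Hydroxylative phenol dearomatisation by a pentavalent iodine reagent, a reaction type known for 2-alkyl-1-naphthols: the naphthol oxygen binds to iodine and an iodine-bound oxygen is delivered within the complex to the ethyl-bearing ortho carbon, which favours ortho over para oxygenation; the C2-symmetric biaryl backbone differentiates the two faces and sets R at the new carbinol carbon; no peracid is present, so the new C3=C4 alkene is not epoxidised.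

Step 7
Reactants: 11 dimethyl squarate (3,4-dimethoxycyclobut-3-ene-1,2-dione)
Product: 13 3-ethyl-4-methoxycyclobut-3-ene-1,2-dione, via carbonyl adduct 12 (not isolated)
Conditions: EtMgBr (1.05 equiv), THF, −78 °C; then conc. HCl, CH2Cl2, rt
Reagents that add atoms: ethylmagnesium bromide, CC[Mg]Br
Why: 1,2-Addition of the Grignard reagent to one of the two equivalent carbonyls, then acid-promoted ionisation of the tertiary alcohol, hydration of the alkoxy-stabilised cation and loss of methanol; this is the standard squarate route to 3-alkyl-4-alkoxycyclobutenediones.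

Step 8
Reactants: 13 3-ethyl-4-methoxycyclobut-3-ene-1,2-dione
Product: 14 3-ethyl-4-hydroxycyclobut-3-ene-1,2-dione
Conditions: 2 M HCl, THF/H2O, 50 °C
Reagents that add atoms: water, O
Why: Acid hydrolysis of a vinylogous ester by addition–elimination; the product is a strong vinylogous acid, isolated by evaporation.

Step 9
Reactants: 14 3-ethyl-4-hydroxycyclobut-3-ene-1,2-dione
Product: 15 3-chloro-4-ethylcyclobut-3-ene-1,2-dione
Conditions: (COCl)2, DMF (cat.), CH2Cl2, 0 °C → rt
Reagents that add atoms: oxalyl chloride, O=C(Cl)C(Cl)=O
Why: The vinylogous carboxylic acid is converted into the vinylogous acid chloride as a carboxylic acid would be (Vilsmeier-type activation); the product is used crude.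

Step 10
Reactants: 10 (2R)-2-ethyl-2-hydroxy-5,6,8-trimethoxynaphthalen-1(2H)-one; 15 3-chloro-4-ethylcyclobut-3-ene-1,2-dione
Product: 16 3-ethyl-4-{[(2R)-2-ethyl-5,6,8-trimethoxy-1-oxo-1,2-dihydronaphthalen-2-yl]oxy}cyclobut-3-ene-1,2-dione
Conditions: LiN(SiMe3)2 (1.05 equiv), THF, −78 °C; then 15, −78 → −40 °C; neutral work-up
Reagents that add atoms: none
Why: Addition–elimination of the lithium alkoxide of the tertiary α-ketol at the chlorine-bearing carbon of the vinylogous acid chloride, a small and highly electrophilic acceptor suited to a hindered oxygen; low temperature holds back α-ketol rearrangement, and the C–O bond at the stereocentre is not involved, so configuration is retained.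

Step 11
Reactants: 4 1-bromo-2,3,5-trimethoxybenzene; 16 3-ethyl-4-{[(2R)-2-ethyl-5,6,8-trimethoxy-1-oxo-1,2-dihydronaphthalen-2-yl]oxy}cyclobut-3-ene-1,2-dione
Product: 18 2-ethyl-3-{[(2R)-2-ethyl-5,6,8-trimethoxy-1-oxo-1,2-dihydronaphthalen-2-yl]oxy}-4-hydroxy-4-(2,3,5-trimethoxyphenyl)cyclobut-2-en-1-one (both carbinol epimers), via aryllithium 17 (not isolated)
Conditions: 4, n-BuLi, THF, −78 °C; then added to 16, THF, −78 °C; aq. NH4Cl at −78 °C
Reagents that add atoms: none
Why: Bromine–lithium exchange and 1,2-addition to the cyclobutenedione: the carbonyl next to the alkoxy-bearing carbon reacts because the other one is deactivated as a vinylogous ester carbonyl, and the strained dione is far more electrophilic than the hindered, methoxyaryl-conjugated ketone C4'; the new carbinol centre forms unselectively, which does not matter because it is destroyed in step 12.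

Step 12
Reactants: 18 2-ethyl-3-{[(2R)-2-ethyl-5,6,8-trimethoxy-1-oxo-1,2-dihydronaphthalen-2-yl]oxy}-4-hydroxy-4-(2,3,5-trimethoxyphenyl)cyclobut-2-en-1-one
Product: 21 (2R)-2-ethyl-2-[(3-ethyl-1,4-dihydroxy-5,7,8-trimethoxynaphthalen-2-yl)oxy]-5,6,8-trimethoxynaphthalen-1(2H)-one, via vinylketene 19 (not isolated), via dienone tautomer 20 (not isolated)
Conditions: PhMe (degassed, dilute), 110 °C, Ar
Reagents that add atoms: none
Why: Moore rearrangement of a 4-aryl-4-hydroxycyclobutenone. Heating breaks the ring bond between the carbonyl carbon and the carbinol carbon by conrotatory 4π electrocyclic opening; the hydroxyl donor rotates outwards, so the aryl group lies cis to the ketene in 19. The ketene carbon (future C4) then bonds to the only unsubstituted ortho carbon of the aryl group (future C4a) in a thermal disrotatory 6π electrocyclisation, which closes the six-membered carbocycle C1–C2–C3–C4–C4a–C8a as dienone 20, and enolisation gives the aromatic naphthalene-1,4-diol 21. No stereocentre is created: the carbinol carbon of 18 becomes sp2, so both epimers converge, and C3' lies outside the reacting π system and keeps its configuration. Site selectivity is structural, since the second ortho position carries a methoxy group, and the ethyl/alkoxy order is inherited from 18. The step needs chemoselectivity against capture of the ketene by the free hydroxyl and against a sigmatropic shift or heterolysis of the allylic tertiary ether; the easy opening of a donor-substituted hydroxycyclobutenone at 110 °C, a dilute non-polar medium and exclusion of acid and oxygen are relied on for this.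

Step 13
Reactants: 21 (2R)-2-ethyl-2-[(3-ethyl-1,4-dihydroxy-5,7,8-trimethoxynaphthalen-2-yl)oxy]-5,6,8-trimethoxynaphthalen-1(2H)-one
Product: 22 3-ethyl-2-{[(2R)-2-ethyl-5,6,8-trimethoxy-1-oxo-1,2-dihydronaphthalen-2-yl]oxy}-5,7,8-trimethoxynaphthalene-1,4-dione
Conditions: Ag2O, Et2O, rt
Reagents that add atoms: none
Why: Two-electron oxidation of a 1,4-hydroquinone to the quinone by monovalent silver under neutral conditions, which spare the allylic tertiary ether.

Step 14
Reactants: 22 3-ethyl-2-{[(2R)-2-ethyl-5,6,8-trimethoxy-1-oxo-1,2-dihydronaphthalen-2-yl]oxy}-5,7,8-trimethoxynaphthalene-1,4-dione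
Product: 23 3-ethyl-2-{[(2R)-2-ethyl-3,4-dihydroxy-5,6,8-trimethoxy-1-oxo-1,2,3,4-tetrahydronaphthalen-2-yl]oxy}-5,7,8-trimethoxynaphthalene-1,4-dione (cis-diol, two diastereomers)
Conditions: OsO4 (cat.), NMO, acetone/H2O, rt
Reagents that add atoms: N-methylmorpholine N-oxide, C[N+]1([O-])CCOCC1; water, O; both oxygens are delivered through osmium tetroxide, O=[Os](=O)(=O)=O
Why: Catalytic OsO4/NMO dihydroxylation: OsO4 adds suprafacially to the electron-rich cis-disubstituted styrene-type C1'=C2' bond, while the tetrasubstituted, electron-poor quinone alkene does not compete; the two new carbinol centres are not controlled and need not be, since both are oxidised in step 15.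

Step 15
Reactants: 23 3-ethyl-2-{[(2R)-2-ethyl-3,4-dihydroxy-5,6,8-trimethoxy-1-oxo-1,2,3,4-tetrahydronaphthalen-2-yl]oxy}-5,7,8-trimethoxynaphthalene-1,4-dione
Product: 24 (3S)-3-ethyl-3-[(3-ethyl-5,7,8-trimethoxy-1,4-dioxo-1,4-dihydronaphthalen-2-yl)oxy]-5,7,8-trimethoxynaphthalene-1,2,4(3H)-trione
Conditions: (COCl)2, DMSO, CH2Cl2, −78 °C; Et3N, −78 → 0 °C
Reagents that add atoms: none
Why: Swern oxidation of both secondary alcohols gives the non-enolisable 1,2-diketone without C–C cleavage; the two carbinol stereocentres vanish and C3' keeps its arrangement, its descriptor changing from R to S only through the change in CIP ranking.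

Step 16
Reactants: 24 (3S)-3-ethyl-3-[(3-ethyl-5,7,8-trimethoxy-1,4-dioxo-1,4-dihydronaphthalen-2-yl)oxy]-5,7,8-trimethoxynaphthalene-1,2,4(3H)-trione
Product: 25 (3S)-3-ethyl-3-[(3-ethyl-5,7,8-trihydroxy-1,4-dioxo-1,4-dihydronaphthalen-2-yl)oxy]-5,7,8-trihydroxynaphthalene-1,2,4(3H)-trione (target CNP0325426.1)
Conditions: BBr3 (excess), CH2Cl2, −78 °C → rt; then H2O, 0 °C
Reagents that add atoms: none
Why: Lewis-acid cleavage of aryl methyl ethers: the four peri ethers (C5, C8, C5', C8') are activated by chelation to the neighbouring carbonyls and the C7/C7' ethers by cyclic borate formation with the adjacent oxygens; C3' now lies between two carbonyls and is quaternary, so its C–O bond can neither ionise nor be displaced, and the acidic work-up avoids base-induced cleavage of the trione.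

## Compound list

1 | 5-bromovanillin (3-bromo-4-hydroxy-5-methoxybenzaldehyde) | COc1cc(C=O)cc(Br)c1O | starting material
2 | 3-bromo-4-hydroxy-5-methoxyphenyl formate | COc1cc(OC=O)cc(Br)c1O | intermediate (not isolated)
3 | 2-bromo-6-methoxybenzene-1,4-diol | COc1cc(O)cc(Br)c1O | intermediate
4 | 1-bromo-2,3,5-trimethoxybenzene | COc1cc(Br)c(OC)c(OC)c1 | intermediate
5 | but-3-enoic acid | C=CCC(=O)O | starting material
6 | (E)-4-(2,3,5-trimethoxyphenyl)but-3-enoic acid | COc1cc(/C=C/CC(=O)O)c(OC)c(OC)c1 | intermediate
7 | (E)-2-ethyl-4-(2,3,5-trimethoxyphenyl)but-3-enoic acid (racemic) | CCC(/C=C/c1cc(OC)cc(OC)c1OC)C(=O)O | intermediate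
8 | 2-ethyl-5,6,8-trimethoxynaphthalen-1-yl acetate | CCc1ccc2c(OC)c(OC)cc(OC)c2c1OC(C)=O | intermediate (not isolated)
9 | 2-ethyl-5,6,8-trimethoxynaphthalen-1-ol | CCc1ccc2c(OC)c(OC)cc(OC)c2c1O | intermediate
10 | (2R)-2-ethyl-2-hydroxy-5,6,8-trimethoxynaphthalen-1(2H)-one | O[C@]1(CC)C=Cc2c(OC)c(OC)cc(OC)c2C1=O | intermediate
11 | dimethyl squarate (3,4-dimethoxycyclobut-3-ene-1,2-dione) | COC1=C(OC)C(=O)C1=O | starting material
12 | 4-ethyl-4-hydroxy-2,3-dimethoxycyclobut-2-en-1-one (racemic) | CCC1(O)C(OC)=C(OC)C1=O | intermediate (not isolated)
13 | 3-ethyl-4-methoxycyclobut-3-ene-1,2-dione | CCC1=C(OC)C(=O)C1=O | intermediate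
14 | 3-ethyl-4-hydroxycyclobut-3-ene-1,2-dione | CCC1=C(O)C(=O)C1=O | intermediate
15 | 3-chloro-4-ethylcyclobut-3-ene-1,2-dione | CCC1=C(Cl)C(=O)C1=O | intermediate
16 | 3-ethyl-4-{[(2R)-2-ethyl-5,6,8-trimethoxy-1-oxo-1,2-dihydronaphthalen-2-yl]oxy}cyclobut-3-ene-1,2-dione | CCC1=C(O[C@]2(CC)C=Cc3c(OC)c(OC)cc(OC)c3C2=O)C(=O)C1=O | intermediate
17 | (2,3,5-trimethoxyphenyl)lithium | [Li]c1cc(OC)cc(OC)c1OC | intermediate (not isolated)
18 | 2-ethyl-3-{[(2R)-2-ethyl-5,6,8-trimethoxy-1-oxo-1,2-dihydronaphthalen-2-yl]oxy}-4-hydroxy-4-(2,3,5-trimethoxyphenyl)cyclobut-2-en-1-one (both C4 epimers) | CCC1=C(O[C@]2(CC)C=Cc3c(OC)c(OC)cc(OC)c3C2=O)C(O)(c2cc(OC)cc(OC)c2OC)C1=O | intermediate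
19 | (3Z)-2-ethyl-3-{[(2R)-2-ethyl-5,6,8-trimethoxy-1-oxo-1,2-dihydronaphthalen-2-yl]oxy}-4-hydroxy-4-(2,3,5-trimethoxyphenyl)buta-1,3-dien-1-one | CCC(=C=O)/C(O[C@]1(CC)C=Cc2c(OC)c(OC)cc(OC)c2C1=O)=C(/O)c1cc(OC)cc(OC)c1OC | intermediate (not isolated)
20 | 3-ethyl-1-hydroxy-5,7,8-trimethoxy-2-{[(2R)-2-ethyl-5,6,8-trimethoxy-1-oxo-1,2-dihydronaphthalen-2-yl]oxy}naphthalen-4(4aH)-one | CCC1=C(O[C@]3(CC)C=Cc4c(OC)c(OC)cc(OC)c4C3=O)C(O)=C2C(OC)=C(OC)C=C(OC)C2C1=O | intermediate (not isolated)
21 | (2R)-2-ethyl-2-[(3-ethyl-1,4-dihydroxy-5,7,8-trimethoxynaphthalen-2-yl)oxy]-5,6,8-trimethoxynaphthalen-1(2H)-one | CCc1c(O)c2c(OC)cc(OC)c(OC)c2c(O)c1O[C@]3(CC)C=Cc4c(OC)c(OC)cc(OC)c4C3=O | intermediate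
22 | 3-ethyl-2-{[(2R)-2-ethyl-5,6,8-trimethoxy-1-oxo-1,2-dihydronaphthalen-2-yl]oxy}-5,7,8-trimethoxynaphthalene-1,4-dione | CCC1=C(O[C@]2(CC)C=Cc3c(OC)c(OC)cc(OC)c3C2=O)C(=O)c2c(OC)c(OC)cc(OC)c2C1=O | intermediate
23 | 3-ethyl-2-{[(2R)-2-ethyl-3,4-dihydroxy-5,6,8-trimethoxy-1-oxo-1,2,3,4-tetrahydronaphthalen-2-yl]oxy}-5,7,8-trimethoxynaphthalene-1,4-dione (cis-3,4-diol, two diastereomers) | CCC1=C(O[C@]2(CC)C(O)C(O)c3c(OC)c(OC)cc(OC)c3C2=O)C(=O)c2c(OC)c(OC)cc(OC)c2C1=O | intermediate
24 | (3S)-3-ethyl-3-[(3-ethyl-5,7,8-trimethoxy-1,4-dioxo-1,4-dihydronaphthalen-2-yl)oxy]-5,7,8-trimethoxynaphthalene-1,2,4(3H)-trione | CCC1=C(O[C@]2(CC)C(=O)C(=O)c3c(OC)c(OC)cc(OC)c3C2=O)C(=O)c2c(OC)c(OC)cc(OC)c2C1=O | intermediate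
25 | (3S)-3-ethyl-3-[(3-ethyl-5,7,8-trihydroxy-1,4-dioxo-1,4-dihydronaphthalen-2-yl)oxy]-5,7,8-trihydroxynaphthalene-1,2,4(3H)-trione | CCC1=C(O[C@]2(CC)C(=O)C(=O)c3c(O)c(O)cc(O)c3C2=O)C(=O)c2c(O)c(O)cc(O)c2C1=O | target

## Step count and least certain steps

Total: 16 steps. Longest linear sequence: 13 steps (steps 1–6 and 10–16, from 1). The squarate branch (steps 7–9) joins at step 10, and 4 is used a second time in step 11.

**Step 12 (key step).** The vinylketene may be captured by the free tertiary hydroxyl (closure to a furanone instead of onto the arene). The allylic tertiary ether may also ionise or shift at the temperature needed for ring opening, because its leaving group is a stabilised enol-type oxygen. Fallback, setting out from 16 and 17: the lithium alkoxide formed in step 11 is trapped with Me3SiCl to give the trimethylsilyl ether F1. Thermolysis of F1 gives the monosilylated hydroquinone F2, a known variant in which no hydroxyl can capture the ketene. Mild aqueous acid in THF removes the silyl group and returns to 21.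

**Step 6.** Facial discrimination by the chiral iodyl reagent may be poor on this peri-methoxylated naphthol, or oxygen may be transferred to the free para carbon with over-oxidation to a quinone. Fallback, setting out from 7: hydrogenation (H2, Pd/C) gives the saturated acid F3, and ring closure (P2O5 in MeSO3H) gives the tetralone F4. Enolate hydroxylation (NaN(SiMe3)2, THF, −78 °C; enantiopure (camphorylsulfonyl)oxaziridine) gives the ketol F5 with the established face control of such reagents on 2-alkyl-1-tetralone enolates. Benzylic dehydrogenation with DDQ, which cannot aromatise the ring because C2 is quaternary, returns to 10.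

**Step 10.** Substitution by the hindered tertiary alkoxide may be slow, so that α-ketol rearrangement of the alkoxide or heterolysis of the product ether (whose leaving group is the anion of a strong vinylogous acid) takes over. Fallback, setting out from 10: the lithium alkoxide is treated with the more electrophilic 3,4-dichlorocyclobut-3-ene-1,2-dione (squaric acid dichloride) to give the chloro ether F6. Ethyl is then introduced by Negishi coupling at the vinylogous acid chloride (EtZnCl, Pd(PPh3)4 cat., THF), returning to 16.

**Step 11.** The aryllithium may attack the ketone C4', may add to the squarate carbonyl next to the ethyl-bearing carbon (favoured sterically by the bulky alkoxy group), or may deprotonate the ethyl CH2. Fallback, setting out from 13 and 17, with the order of events reversed: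
- Addition of 17 to 13 gives the cyclobutenone F7.
- Thermolysis gives the hydroquinone F8, and Ag2O gives the methoxyquinone F9.
- Hydrolysis of the quinone vinylogous methyl ester gives the hydroxyquinone F10, and (COCl)2/DMF gives the chloroquinone F11.
- Substitution of chloride by the lithium alkoxide of 10 returns to 22.

This gives up the advantage of making the hindered ether on the squarate and is held in reserve only.

**Step 16.** Cleavage of the two non-chelated C7/C7' ethers may be incomplete under conditions mild enough for the vinylogous ester linkage, or bromide may cleave the C2–O bond by addition–elimination at the boron-activated quinone. Fallback, setting out from 24, a staged deprotection: BCl3 (CH2Cl2, −78 → 0 °C) removes only the four chelation-activated peri ethers to give the tetraphenol F12. The two remaining guaiacol-type ethers are then cleaved by iodide within a magnesium chelate (MgI2·OEt2, warm toluene), a nucleophilic and not a Lewis-acidic mode, returning to 25.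

## Further compounds

F1 | step 12 | 2-ethyl-3-{[(2R)-2-ethyl-5,6,8-trimethoxy-1-oxo-1,2-dihydronaphthalen-2-yl]oxy}-4-(2,3,5-trimethoxyphenyl)-4-[(trimethylsilyl)oxy]cyclobut-2-en-1-one | CCC1=C(O[C@]2(CC)C=Cc3c(OC)c(OC)cc(OC)c3C2=O)C(O[Si](C)(C)C)(c2cc(OC)cc(OC)c2OC)C1=O
F2 | step 12 | (2R)-2-ethyl-2-({3-ethyl-4-hydroxy-5,7,8-trimethoxy-1-[(trimethylsilyl)oxy]naphthalen-2-yl}oxy)-5,6,8-trimethoxynaphthalen-1(2H)-one | CCc1c(O)c2c(OC)cc(OC)c(OC)c2c(O[Si](C)(C)C)c1O[C@]3(CC)C=Cc4c(OC)c(OC)cc(OC)c4C3=O
F3 | step 6 | 2-ethyl-4-(2,3,5-trimethoxyphenyl)butanoic acid (racemic) | CCC(CCc1cc(OC)cc(OC)c1OC)C(=O)O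
F4 | step 6 | 2-ethyl-5,6,8-trimethoxy-3,4-dihydronaphthalen-1(2H)-one (racemic) | CCC1CCc2c(OC)c(OC)cc(OC)c2C1=O
F5 | step 6 | (2R)-2-ethyl-2-hydroxy-5,6,8-trimethoxy-3,4-dihydronaphthalen-1(2H)-one | O[C@]1(CC)CCc2c(OC)c(OC)cc(OC)c2C1=O
F6 | step 10 | 3-chloro-4-{[(2R)-2-ethyl-5,6,8-trimethoxy-1-oxo-1,2-dihydronaphthalen-2-yl]oxy}cyclobut-3-ene-1,2-dione | ClC1=C(O[C@]2(CC)C=Cc3c(OC)c(OC)cc(OC)c3C2=O)C(=O)C1=O
F7 | step 11 | 2-ethyl-4-hydroxy-3-methoxy-4-(2,3,5-trimethoxyphenyl)cyclobut-2-en-1-one (racemic) | CCC1=C(OC)C(O)(c2cc(OC)cc(OC)c2OC)C1=O
F8 | step 11 | 3-ethyl-2,5,7,8-tetramethoxynaphthalene-1,4-diol | CCc1c(O)c2c(OC)cc(OC)c(OC)c2c(O)c1OC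
F9 | step 11 | 3-ethyl-2,5,7,8-tetramethoxynaphthalene-1,4-dione | CCC1=C(OC)C(=O)c2c(OC)c(OC)cc(OC)c2C1=O
F10 | step 11 | 3-ethyl-2-hydroxy-5,7,8-trimethoxynaphthalene-1,4-dione | CCC1=C(O)C(=O)c2c(OC)c(OC)cc(OC)c2C1=O
F11 | step 11 | 2-chloro-3-ethyl-5,7,8-trimethoxynaphthalene-1,4-dione | CCC1=C(Cl)C(=O)c2c(OC)c(OC)cc(OC)c2C1=O
F12 | step 16 | (3S)-3-ethyl-3-[(3-ethyl-5,8-dihydroxy-7-methoxy-1,4-dioxo-1,4-dihydronaphthalen-2-yl)oxy]-5,8-dihydroxy-7-methoxynaphthalene-1,2,4(3H)-trione | CCC1=C(O[C@]2(CC)C(=O)C(=O)c3c(O)c(OC)cc(O)c3C2=O)C(=O)c2c(O)c(OC)cc(O)c2C1=O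
A1 | alternative 1 | 2,2'-oxybis(3-ethyl-5,7,8-trimethoxynaphthalene-1,4-dione) | CCC1=C(OC2=C(CC)C(=O)c3c(OC)cc(OC)c(OC)c3C2=O)C(=O)c2c(OC)c(OC)cc(OC)c2C1=O
A2 | alternative 1 | (3S)-3-ethyl-3-[(3-ethyl-5,7,8-trimethoxy-1,4-dioxo-1,4-dihydronaphthalen-2-yl)oxy]-5,7,8-trimethoxynaphthalene-1,2,4(3H)-trione (identical with 24) | CCC1=C(O[C@]2(CC)C(=O)C(=O)c3c(OC)c(OC)cc(OC)c3C2=O)C(=O)c2c(OC)c(OC)cc(OC)c2C1=O
A3 | alternative 2 | 3,4,6-trimethoxy-2-(3-oxopentyl)benzaldehyde | CCC(=O)CCc1c(OC)c(OC)cc(OC)c1C=O
A4 | alternative 2 | (2R)-2-ethyl-2-hydroxy-5,6,8-trimethoxy-3,4-dihydronaphthalen-1(2H)-one | O[C@]1(CC)CCc2c(OC)c(OC)cc(OC)c2C1=O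
A5 | alternative 3 | pentacarbonyl[methoxy(2,4,5-trimethoxyphenyl)methylidene]chromium | COC(=[Cr](=C=O)(=C=O)(=C=O)(=C=O)=C=O)c1cc(OC)c(OC)cc1OC
A6 | alternative 3 | tert-butyl{[(1S,2R)-2-(but-1-yn-1-yloxy)-2-ethyl-5,6,8-trimethoxy-1,2-dihydronaphthalen-1-yl]oxy}dimethylsilane | CCC#CO[C@]1(CC)C=Cc2c(OC)c(OC)cc(OC)c2[C@@H]1O[Si](C)(C)C(C)(C)C
A7 | alternative 3 | 2-{[(1S,2R)-1-[(tert-butyldimethylsilyl)oxy]-2-ethyl-5,6,8-trimethoxy-1,2-dihydronaphthalen-2-yl]oxy}-3-ethyl-4,5,7,8-tetramethoxynaphthalen-1-ol | CCc1c(OC)c2c(OC)cc(OC)c(OC)c2c(O)c1O[C@]1(CC)C=Cc2c(OC)c(OC)cc(OC)c2[C@@H]1O[Si](C)(C)C(C)(C)C
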